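The anisyl-bearing pyranone ring (O1, C2, C3, C4, C4a, C8a) is a cyclised 2'-hydroxychalcone: O1 is a phloroglucinol-ring hydroxyl ortho to the C4 ketone, C2 the β-carbon of a C2=C3–C4=O enone, and C3–H is epimerisable. The hydroxyphenyl flavanone unit (2''R,3''S) is therefore made first, by rhodium-catalysed asymmetric arylation of a chromone and trans-selective C3'' alkylation; an anisylidene is then condensed onto the side chain, giving a 2'-hydroxychalcone whose α-carbon carries the finished flavanone. The key step closes O1–C2 by a cinchona-thiourea-catalysed 6-endo oxa-Michael addition: it forms the second heterocycle, sets C2 (S) by catalyst control and C3 (R) by equilibration, and turns any facial error into a separable diastereomer.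

Key step: step 8

Locants: unprimed (O1, C2, C3, C4) for the anisyl flavanone (unit 1), doubly primed for the hydroxyphenyl flavanone (unit 2); 2'–6' are the positions of the aroyl ring in the open chalcone.

Assumption: the senses of induction of the diphosphine in step 2 and of the alkaloid thiourea in step 8 are taken by analogy with simpler chromones and chalcones; if a test shows the opposite sense, the mirror-image ligand or the quinidine-derived pseudo-enantiomer is used and nothing else changes.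

Step 1
Reactants: 1 5,7-dihydroxychromone; 2 benzyl bromide
Product: 3 5,7-bis(benzyloxy)chromone
Conditions: BnBr (2.5 equiv), K2CO3 (3 equiv), Bu4NI (cat.), DMF, 70 °C
Reagents that add atoms: benzyl bromide, BrCc1ccccc1
Why: Double Williamson etherification (SN2 at the benzylic bromide) of the two phenoxides; warm DMF is needed for the 5-OH that is hydrogen-bonded to the C4 carbonyl, and the chromone ring is stable to carbonate.

Step 2
Reactants: 3 5,7-bis(benzyloxy)chromone; 4 4-(benzyloxy)phenylboronic acid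
Product: 5 (2R)-5,7-bis(benzyloxy)-2-[4-(benzyloxy)phenyl]chroman-4-one
Conditions: [Rh(OH)(cod)]2 (2.5 mol %), (R)-MeO-F12-BIPHEP [(R)-2,2'-bis[bis(3,4,5-trifluorophenyl)phosphino]-6,6'-dimethoxy-1,1'-biphenyl] (5.5 mol %), 4 (2.5 equiv), toluene/H2O 10:1, 25 °C
Reagents that add atoms: 4-(benzyloxy)phenylboronic acid, OB(O)c1ccc(OCc2ccccc2)cc1
Why: Rhodium-catalysed asymmetric 1,4-addition of an arylboronic acid to a cyclic enone (Hayashi–Miyaura reaction), known for chromones: the aryl–rhodium complex of the chiral diphosphine carbometalates one enantioface of the C2''=C3'' bond and thereby sets C2'' (R), and water protonates the resulting rhodium enolate.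

Step 3
Reactants: 6 1,3,5-tris(benzyloxy)benzene; 7 bromoacetyl bromide
Product: 8 2-bromo-1-[2,4,6-tris(benzyloxy)phenyl]ethan-1-one
Conditions: BrCH2COBr (1.1 equiv), ZnCl2 (1.2 equiv), CH2Cl2/Et2O, 0 °C
Reagents that add atoms: bromoacetyl bromide, O=C(Br)CBr
Why: Friedel–Crafts acylation of a strongly activated arene whose three free ring positions are equivalent, so only one mono-ketone can form; the mild Lewis acid at 0 °C should leave the benzyl ethers alone.

Step 4
Reactants: 5 (2R)-5,7-bis(benzyloxy)-2-[4-(benzyloxy)phenyl]chroman-4-one; 8 2-bromo-1-[2,4,6-tris(benzyloxy)phenyl]ethan-1-one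
Product: 10 (2R,3S)-5,7-bis(benzyloxy)-2-[4-(benzyloxy)phenyl]-3-{2-oxo-2-[2,4,6-tris(benzyloxy)phenyl]ethyl}chroman-4-one (2,3-trans), via lithium enolate 9 (not isolated)
Conditions: LiN(SiMe3)2 (1.05 equiv), THF, −78 °C; 8 (1.2 equiv), −78 → −40 °C; AcOH quench at −78 °C
Reagents that add atoms: 2-bromo-1-[2,4,6-tris(benzyloxy)phenyl]ethan-1-one (8), O=C(CBr)c1c(OCc2ccccc2)cc(OCc2ccccc2)cc1OCc1ccccc1
Why: Alkylation of a kinetic lithium enolate with a phenacyl-type bromide (SN2), whose doubly ortho-substituted carbonyl resists 1,2-attack; the electrophile enters anti to the C2'' aryl group and C3'' is in any case epimerisable to the more stable 2'',3''-trans arrangement (3''S), while the low temperature suppresses E1cB opening of the pyranone.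

Step 5
Reactants: 10 (2R,3S)-5,7-bis(benzyloxy)-2-[4-(benzyloxy)phenyl]-3-{2-oxo-2-[2,4,6-tris(benzyloxy)phenyl]ethyl}chroman-4-one; 11 4-methoxybenzaldehyde
Product: 14 (2R,3S)-5,7-bis(benzyloxy)-2-[4-(benzyloxy)phenyl]-3-{1-hydroxy-1-(4-methoxyphenyl)-3-oxo-3-[2,4,6-tris(benzyloxy)phenyl]propan-2-yl}chroman-4-one (mixture at the two new centres), via dibutylboron enolate 12 (not isolated), via boron aldolate 13 (not isolated)
Conditions: Bu2BOTf (1.5 equiv), i-Pr2NEt (2 equiv), CH2Cl2, −78 → 0 °C; 11 (1.5 equiv), −78 → −20 °C; pH 7 buffer, MeOH, 30% H2O2, 0 °C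
Reagents that add atoms: 4-methoxybenzaldehyde, COc1ccc(C=O)cc1
Why: Boron-mediated aldol addition: Bu2BOTf and the hindered amine enolise the unhindered CH2 next to the side-chain ketone (a mesityl-ketone-like enolate) in preference to the tertiary C3''–H, and the boron enolate adds to the aldehyde under conditions too mild to open the flavanone; the two new centres are left uncontrolled because step 6 removes both.

Step 6
Reactants: 14 the aldol adduct of step 5
Product: 16 (2R,3S)-5,7-bis(benzyloxy)-2-[4-(benzyloxy)phenyl]-3-{(1E)-1-(4-methoxyphenyl)-3-oxo-3-[2,4,6-tris(benzyloxy)phenyl]prop-1-en-2-yl}chroman-4-one, via mesylate 15 (not isolated)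
Conditions: MsCl (1.5 equiv), Et3N (4 equiv), CH2Cl2, 0 → 25 °C
Reagents that add atoms: none
Why: Mesylation followed by E1cB β-elimination of the β-mesyloxy ketone gives the conjugated trisubstituted enone, expected as the E isomer with anisyl trans to the aroyl group; every phenol of the aroyl ring is still benzylated, so no cyclisation can occur at this stage.

Step 7
Reactants: 16 the hexabenzylated chalcone–flavanone of step 6
Product: 18 (2R,3S)-7-(benzyloxy)-2-[4-(benzyloxy)phenyl]-3-{(1E)-3-[2,4-bis(benzyloxy)-6-hydroxyphenyl]-1-(4-methoxyphenyl)-3-oxoprop-1-en-2-yl}-5-hydroxychroman-4-one, via dichloroboron chelate 17 (not isolated)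
Conditions: BCl3 (2.5 equiv), CH2Cl2, −78 °C; MeOH, then pH 5 buffer
Reagents that add atoms: none
Why: Chelation-controlled Lewis-acid dealkylation: BCl3 binds each ketone oxygen and cleaves only a benzyl ether ortho (peri) to it through a six-membered boron chelate, a selectivity well known for 2'-alkoxychalcones and 5-alkoxyflavanones, so the remote benzyl ethers, the methyl ether and the enone survive.

Step 8
Reactants: 18 the 2'-hydroxychalcone–flavanone of step 7
Product: 20 (2S,3R)-5,7-bis(benzyloxy)-3-[(2R,3S)-7-(benzyloxy)-2-[4-(benzyloxy)phenyl]-5-hydroxy-4-oxochroman-3-yl]-2-(4-methoxyphenyl)chroman-4-one, via cis C3-epimer 19 (not isolated)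
Conditions: quinine-derived thiourea N-[3,5-bis(trifluoromethyl)phenyl]-N'-[(8α,9S)-6'-methoxycinchonan-9-yl]thiourea (20 mol %), toluene, −20 °C; then 20 °C
Reagents that add atoms: none
Why: The quinuclidine nitrogen of the catalyst takes the proton of the single free 2'-OH while the thiourea hydrogen-bonds the C4 carbonyl, and the phenoxide oxygen adds to C2, the β-carbon of the C2=C3–C4=O enone, giving a thiourea-bound enolate that is protonated at C3. The closest known reaction is the cinchona-thiourea-catalysed enantioselective intramolecular oxa-Michael cyclisation of 2'-hydroxychalcones to flavanones, the laboratory counterpart of the chalcone isomerase reaction. The pyranone ring closes in the 6-endo-trig mode. C2 (S) should be set by the catalyst, which shields one face of the enone (reagent control), whereas C3 (R) is set by the substrate: kinetic protonation may give some cis epimer 19, which should equilibrate through the enol to the trans, diequatorial arrangement on warming. The step needs facial selectivity at C2 and chemoselectivity for one phenol; the latter is secured because only the 2'-OH can reach an acceptor carbon through a six-membered transition state, the 5''-OH being tied to C4''=O with no enone within reach, and unit 2 should not open because its C3''–H is not acidic enough for a tertiary amine at −20 °C. Because unit 2 is already a single enantiomer, a mis-selected C2 epimer is a diastereomer and can be removed by chromatography.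

Step 9
Reactants: 20 the tetrabenzylated biflavanone of step 8
Product: 21 (2S,3R)-5,7-dihydroxy-3-[(2R,3S)-5,7-dihydroxy-2-(4-hydroxyphenyl)-4-oxochroman-3-yl]-2-(4-methoxyphenyl)chroman-4-one (CNP0196568.3)
Conditions: H2 (1 atm), Pd/C (10 wt %), EtOAc/MeOH, 25 °C
Reagents that add atoms: none
Why: Hydrogenolysis of the four remaining aryl benzyl ethers over palladium on carbon under neutral conditions, which leave the aryl methyl ether, both ketones and all four stereocentres untouched.

Compound list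
1 | 5,7-dihydroxy-4H-chromen-4-one | O=c1ccoc2cc(O)cc(O)c12 | starting material
2 | benzyl bromide | BrCc1ccccc1 | starting material
3 | 5,7-bis(benzyloxy)-4H-chromen-4-one | O=c1ccoc2cc(OCc3ccccc3)cc(OCc3ccccc3)c12 | intermediate
4 | 4-(benzyloxy)phenylboronic acid | OB(O)c1ccc(OCc2ccccc2)cc1 | starting material
5 | (2R)-5,7-bis(benzyloxy)-2-[4-(benzyloxy)phenyl]chroman-4-one | O=C1C[C@H](c2ccc(OCc3ccccc3)cc2)Oc2cc(OCc3ccccc3)cc(OCc3ccccc3)c12 | intermediate
6 | 1,3,5-tris(benzyloxy)benzene | c1ccc(COc2cc(OCc3ccccc3)cc(OCc3ccccc3)c2)cc1 | starting material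
7 | bromoacetyl bromide | O=C(Br)CBr | starting material
8 | 2-bromo-1-[2,4,6-tris(benzyloxy)phenyl]ethan-1-one | O=C(CBr)c1c(OCc2ccccc2)cc(OCc2ccccc2)cc1OCc1ccccc1 | intermediate
9 | lithium (2R)-5,7-bis(benzyloxy)-2-[4-(benzyloxy)phenyl]-2H-chromen-4-olate (enolate of 5) | [Li+].[O-]C1=C[C@H](c2ccc(OCc3ccccc3)cc2)Oc2cc(OCc3ccccc3)cc(OCc3ccccc3)c12 | intermediate
10 | (2R,3S)-5,7-bis(benzyloxy)-2-[4-(benzyloxy)phenyl]-3-{2-oxo-2-[2,4,6-tris(benzyloxy)phenyl]ethyl}chroman-4-one | O=C(C[C@@H]1C(=O)c2c(OCc3ccccc3)cc(OCc3ccccc3)cc2O[C@H]1c1ccc(OCc2ccccc2)cc1)c1c(OCc2ccccc2)cc(OCc2ccccc2)cc1OCc1ccccc1 | intermediate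
11 | 4-methoxybenzaldehyde | COc1ccc(C=O)cc1 | starting material
12 | (Z)-dibutylboron enolate of the side-chain ketone of 10 | CCCCB(CCCC)O/C(=C\[C@@H]1C(=O)c2c(OCc3ccccc3)cc(OCc3ccccc3)cc2O[C@H]1c1ccc(OCc2ccccc2)cc1)c1c(OCc2ccccc2)cc(OCc2ccccc2)cc1OCc1ccccc1 | intermediate
13 | dibutylboron aldolate of 14 (O-boron on the new carbinol, new centres unassigned) | COc1ccc(C(OB(CCCC)CCCC)C(C(=O)c2c(OCc3ccccc3)cc(OCc3ccccc3)cc2OCc2ccccc2)[C@@H]2C(=O)c3c(OCc4ccccc4)cc(OCc4ccccc4)cc3O[C@H]2c2ccc(OCc3ccccc3)cc2)cc1 | intermediate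
14 | (2R,3S)-5,7-bis(benzyloxy)-2-[4-(benzyloxy)phenyl]-3-{1-hydroxy-1-(4-methoxyphenyl)-3-oxo-3-[2,4,6-tris(benzyloxy)phenyl]propan-2-yl}chroman-4-one (new centres unassigned) | COc1ccc(C(O)C(C(=O)c2c(OCc3ccccc3)cc(OCc3ccccc3)cc2OCc2ccccc2)[C@@H]2C(=O)c3c(OCc4ccccc4)cc(OCc4ccccc4)cc3O[C@H]2c2ccc(OCc3ccccc3)cc2)cc1 | intermediate
15 | methanesulfonate of 14 at the benzylic carbinol | COc1ccc(C(OS(C)(=O)=O)C(C(=O)c2c(OCc3ccccc3)cc(OCc3ccccc3)cc2OCc2ccccc2)[C@@H]2C(=O)c3c(OCc4ccccc4)cc(OCc4ccccc4)cc3O[C@H]2c2ccc(OCc3ccccc3)cc2)cc1 | intermediate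
16 | (2R,3S)-5,7-bis(benzyloxy)-2-[4-(benzyloxy)phenyl]-3-{(1E)-1-(4-methoxyphenyl)-3-oxo-3-[2,4,6-tris(benzyloxy)phenyl]prop-1-en-2-yl}chroman-4-one | COc1ccc(/C=C(/C(=O)c2c(OCc3ccccc3)cc(OCc3ccccc3)cc2OCc2ccccc2)[C@@H]2C(=O)c3c(OCc4ccccc4)cc(OCc4ccccc4)cc3O[C@H]2c2ccc(OCc3ccccc3)cc2)cc1 | intermediate
17 | bis(dichloroboryl) ether of 18 (O–BCl2 at the 2'-oxygen and at the 5''-oxygen, each chelated to its ketone) | COc1ccc(/C=C(/C(=O)c2c(OB(Cl)Cl)cc(OCc3ccccc3)cc2OCc2ccccc2)[C@@H]2C(=O)c3c(OB(Cl)Cl)cc(OCc4ccccc4)cc3O[C@H]2c2ccc(OCc3ccccc3)cc2)cc1 | intermediate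
18 | (2R,3S)-7-(benzyloxy)-2-[4-(benzyloxy)phenyl]-3-{(1E)-3-[2,4-bis(benzyloxy)-6-hydroxyphenyl]-1-(4-methoxyphenyl)-3-oxoprop-1-en-2-yl}-5-hydroxychroman-4-one | COc1ccc(/C=C(/C(=O)c2c(O)cc(OCc3ccccc3)cc2OCc2ccccc2)[C@@H]2C(=O)c3c(O)cc(OCc4ccccc4)cc3O[C@H]2c2ccc(OCc3ccccc3)cc2)cc1 | intermediate
19 | (2S,3S)-5,7-bis(benzyloxy)-3-[(2R,3S)-7-(benzyloxy)-2-[4-(benzyloxy)phenyl]-5-hydroxy-4-oxochroman-3-yl]-2-(4-methoxyphenyl)chroman-4-one (2,3-cis epimer of 20) | COc1ccc([C@H]2Oc3cc(OCc4ccccc4)cc(OCc4ccccc4)c3C(=O)[C@H]2[C@@H]2C(=O)c3c(O)cc(OCc4ccccc4)cc3O[C@H]2c2ccc(OCc3ccccc3)cc2)cc1 | intermediate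
20 | (2S,3R)-5,7-bis(benzyloxy)-3-[(2R,3S)-7-(benzyloxy)-2-[4-(benzyloxy)phenyl]-5-hydroxy-4-oxochroman-3-yl]-2-(4-methoxyphenyl)chroman-4-one | COc1ccc([C@H]2Oc3cc(OCc4ccccc4)cc(OCc4ccccc4)c3C(=O)[C@@H]2[C@@H]2C(=O)c3c(O)cc(OCc4ccccc4)cc3O[C@H]2c2ccc(OCc3ccccc3)cc2)cc1 | intermediate
21 | (2S,3R)-5,7-dihydroxy-3-[(2R,3S)-5,7-dihydroxy-2-(4-hydroxyphenyl)-4-oxochroman-3-yl]-2-(4-methoxyphenyl)chroman-4-one | COc1ccc([C@H]2Oc3cc(O)cc(O)c3C(=O)[C@@H]2[C@@H]2C(=O)c3c(O)cc(O)cc3O[C@H]2c2ccc(O)cc2)cc1 | target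

Total step count: 9. Longest linear sequence: 8 steps (steps 1, 2, 4, 5, 6, 7, 8, 9; step 3 makes the side-chain electrophile).

Steps most likely to fail

Step 8. The catalyst may discriminate poorly between the two faces of an unactivated, α-branched enone, and an uncatalysed background cyclisation may add to this, so that both C2 series form. The fallback sets out from 18 and comes back at 20. Catalyst control is given up: 18 is cyclised under kinetic conditions with an achiral amine (Et3N, toluene, 0 °C, then 20 °C for C3 equilibration). Because unit 2 is already a single enantiomer, the two products are diastereomers, the wanted 20 and the unwanted (2R,3S,2''R,3''S) diastereomer F1. They are separated by chromatography or crystallisation, and 20 goes on to step 9; the enantiomeric purity then rests on step 2 alone.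

Step 4. The lithium enolate may open the pyranone by β-elimination, or take bromine from the bromoketone, faster than it is C-alkylated. The fallback sets out from 5 and comes back at 10. Compound 5 is deprotonated in the presence of Me3SiCl (LiN(SiMe3)2, THF, −78 °C, internal quench) to give the trimethylsilyl enol ether F2, so that no free enolate persists. F2 is then alkylated by a radical instead of a polar path: 8, Ir(ppy)3 (1 mol %), 2,6-lutidine, MeCN, blue LEDs, 25 °C. The excited photocatalyst cleaves the C–Br bond reductively, the α-keto radical adds to C3'' of the enol ether, and oxidation with loss of the silyl group returns the ketone, which should settle as trans 10 on work-up.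

Step 5. Enolisation may occur at C3'' instead of the side-chain CH2, or the Lewis acid may damage unit 2, so that the aldol adduct is not obtained cleanly. The fallback sets out from 10 and comes back at 16, bypassing steps 5 and 6, and uses no enolate. α-Methylenation of 10 with paraformaldehyde (formaldehyde, C=O) and N-methylanilinium trifluoroacetate (THF, 65 °C; Mannich condensation and elimination, possible only at the CH2) gives the α-methylene ketone F3. A Mizoroki–Heck arylation with 4-iodoanisole (COc1ccc(I)cc1; Pd(OAc)2, Bu4NCl, NaHCO3, DMF, 70 °C) then delivers 16. β-Hydride elimination toward the new benzylic CH2 gives the conjugated E-enone, whereas elimination toward C3''–H would require a tetrasubstituted alkene.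

Further compounds
F1 | step 8 | (2R,3S)-5,7-bis(benzyloxy)-3-[(2R,3S)-7-(benzyloxy)-2-[4-(benzyloxy)phenyl]-5-hydroxy-4-oxochroman-3-yl]-2-(4-methoxyphenyl)chroman-4-one | COc1ccc([C@@H]2Oc3cc(OCc4ccccc4)cc(OCc4ccccc4)c3C(=O)[C@H]2[C@@H]2C(=O)c3c(O)cc(OCc4ccccc4)cc3O[C@H]2c2ccc(OCc3ccccc3)cc2)cc1
F2 | step 4 | {[(2R)-5,7-bis(benzyloxy)-2-[4-(benzyloxy)phenyl]-2H-chromen-4-yl]oxy}trimethylsilane | C[Si](C)(C)OC1=C[C@H](c2ccc(OCc3ccccc3)cc2)Oc2cc(OCc3ccccc3)cc(OCc3ccccc3)c12
F3 | step 5 | (2R,3S)-5,7-bis(benzyloxy)-2-[4-(benzyloxy)phenyl]-3-{3-oxo-3-[2,4,6-tris(benzyloxy)phenyl]prop-1-en-2-yl}chroman-4-one | C=C(C(=O)c1c(OCc2ccccc2)cc(OCc2ccccc2)cc1OCc1ccccc1)[C@@H]1C(=O)c2c(OCc3ccccc3)cc(OCc3ccccc3)cc2O[C@H]1c1ccc(OCc2ccccc2)cc1
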